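**Retrosynthetic overview**

Numbering: C4 = CMe2 carbon, C5=C6 = ring alkene, C7 = CH2, C8 = CHMe, C9 = quaternary carbon, C10 = ring-fusion CH, C11 = CH2 link to the quinone.
- The quinone substituents go on last (amine for the methoxy group far from the chain, hydroxide for the one beside it); the C11–quinone bond comes from decarboxylative radical addition of the decalinylacetic acid to 2,5-dimethoxybenzoquinone.
- The strategy rests on ring B (C5, C6, C7, C8, C9, C10): it is opened at the crowded C8–C9 bond, tertiary C8 beside quaternary C9. This leaves ring A with an exocyclic C5=C6 alkene, a vinyl group at C8 and a Z β-methyl enoate (C9=C11) on C10, the only stereocentre; HAT to the vinyl group and 6-exo addition of the C8 radical to C9 remake the bond.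
- The enoate comes from an ynoate and Me2CuLi, so no enolisable ketone sits next to C10. The ynoate comes from the C10 aldehyde, which a Still–Wittig [2,3] shift delivers from an (R)-homoallylic alcohol (asymmetric allylboration of the Shapiro-derived enal).
- Ring order: ring A is bought, ring B is closed in the key step, the bought quinone ring is joined after it.

Key step: step 10

Remark on the chemistry: the allylboration is assumed to follow the sense known for aryl and alkenyl aldehydes (the (R)-acid giving Re-face attack); were it reversed, the (S)-acid would be used and nothing else changes.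

**Route**

Step 1
Reactants: 1 2,2-dimethylcyclohexanone; 2 2,4,6-tri(propan-2-yl)benzenesulfonohydrazide
Product: 3 (E)-N′-(2,2-dimethylcyclohexylidene)-2,4,6-tri(propan-2-yl)benzenesulfonohydrazide
Conditions: cat. HCl, MeOH, 23 °C
Reagents that add atoms: none
Why: Acid-catalysed hydrazone formation; the sulfonamide nitrogen should settle anti to the quaternary carbon, syn to the only α-CH2.

Step 2
Reactants: 3 (E)-N′-(2,2-dimethylcyclohexylidene)-2,4,6-tri(propan-2-yl)benzenesulfonohydrazide
Product: 5 6,6-dimethylcyclohex-1-ene-1-carbaldehyde, via vinyllithium 4 (not isolated)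
Conditions: n-BuLi (2.2 equiv), TMEDA, THF/hexane, −78 → 0 °C; DMF, −78 → 23 °C; H2O
Reagents that add atoms: N,N-dimethylformamide CN(C)C=O
Why: Shapiro reaction: deprotonation at NH and at the single α-CH2, then loss of sulfinate and N2, gives the vinyllithium regiospecifically, and DMF formylates it.

Step 3
Reactants: 5 6,6-dimethylcyclohex-1-ene-1-carbaldehyde; 6 allylboronic acid pinacol ester
Product: 8 (1R)-1-(6,6-dimethylcyclohex-1-en-1-yl)but-3-en-1-ol, via pinacol borate ester 7 (not isolated)
Conditions: (R)-3,3′-bis(2,4,6-triisopropylphenyl)-1,1′-binaphthyl-2,2′-diyl hydrogen phosphate (5 mol%), toluene, −30 °C; aqueous work-up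
Reagents that add atoms: none
Why: Chiral phosphoric acid-catalysed allylboration through a closed chair transition state in which the acid binds the boronate oxygen; the (R)-acid should place the allyl group on the Re face of the formyl group and so set the (R)-carbinol centre, and work-up cleaves the borate ester.

Step 4
Reactants: 8 (1R)-1-(6,6-dimethylcyclohex-1-en-1-yl)but-3-en-1-ol
Product: 9 tributyl({[(1R)-1-(6,6-dimethylcyclohex-1-en-1-yl)but-3-en-1-yl]oxy}methyl)stannane
Conditions: KH, Bu3SnCH2I, THF, 0 → 23 °C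
Reagents that add atoms: (iodomethyl)tributylstannane CCCC[Sn](CCCC)(CCCC)CI
Why: Williamson etherification of the potassium alkoxide with the reactive α-stannyl iodide; the stereocentre is not touched.

Step 5
Reactants: 9 tributyl({[(1R)-1-(6,6-dimethylcyclohex-1-en-1-yl)but-3-en-1-yl]oxy}methyl)stannane
Product: 11 [(1R,2E)-2-(but-3-en-1-ylidene)-3,3-dimethylcyclohexyl]methanol, via alkoxymethyllithium 10 (not isolated)
Conditions: n-BuLi, THF, −78 °C; H2O
Reagents that add atoms: none
Why: Tin–lithium exchange and Still–Wittig [2,3]-sigmatropic shift through an envelope transition state with the allyl group of the carbinol pseudoaxial, away from the C4 methyl groups (A1,2 strain); this puts C7 cis to C10 on the new C5=C6 alkene, and the suprafacial shift carries the (R)-carbinol configuration to (R)-C10, while any minor alkene isomer has the wrong geometry for ring closure and is removed here.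

Step 6
Reactants: 11 [(1R,2E)-2-(but-3-en-1-ylidene)-3,3-dimethylcyclohexyl]methanol
Product: 12 (1R,2E)-2-(but-3-en-1-ylidene)-3,3-dimethylcyclohexane-1-carbaldehyde
Conditions: Dess–Martin periodinane, NaHCO3, CH2Cl2, 0 °C; used at once
Reagents that add atoms: none
Why: Buffered Dess–Martin oxidation stops at the aldehyde under near-neutral conditions, which should keep the β,γ-unsaturated α-stereocentre from epimerising or moving into conjugation.

Step 7
Reactants: 12 (1R,2E)-2-(but-3-en-1-ylidene)-3,3-dimethylcyclohexane-1-carbaldehyde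
Product: 13 (1S,2E)-2-(but-3-en-1-ylidene)-1-(2,2-dibromoethenyl)-3,3-dimethylcyclohexane
Conditions: CBr4, PPh3, Zn, CH2Cl2, 23 °C; then 12, 0 °C
Reagents that add atoms: carbon tetrabromide BrC(Br)(Br)Br
Why: Corey–Fuchs dibromo-olefination with the ylide preformed from CBr4, PPh3 and Zn is a neutral Wittig reaction, so C10 keeps its configuration (the descriptor changes only through the priority rules).

Step 8
Reactants: 13 (1S,2E)-2-(but-3-en-1-ylidene)-1-(2,2-dibromoethenyl)-3,3-dimethylcyclohexane
Product: 15 methyl 3-[(1S,2E)-2-(but-3-en-1-ylidene)-3,3-dimethylcyclohexyl]prop-2-ynoate, via lithium acetylide 14 (not isolated)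
Conditions: n-BuLi (2.1 equiv), THF, −78 °C; ClCO2Me, −78 → 0 °C
Reagents that add atoms: methyl chloroformate COC(=O)Cl
Why: Second stage of the Corey–Fuchs sequence: bromine–lithium exchange, α-elimination with 1,2-hydrogen shift (Fritsch–Buttenberg–Wiechell) and deprotonation give the lithium acetylide, which methyl chloroformate acylates; exchange at −78 °C is faster than removal of the C10 hydrogen.

Step 9
Reactants: 15 methyl 3-[(1S,2E)-2-(but-3-en-1-ylidene)-3,3-dimethylcyclohexyl]prop-2-ynoate
Product: 17 methyl (2Z)-3-[(1S,2E)-2-(but-3-en-1-ylidene)-3,3-dimethylcyclohexyl]but-2-enoate, via alkenylcuprate 16 (not isolated)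
Conditions: Me2CuLi (from CuI, 2 MeLi), THF, −78 °C; aq. NH4Cl, −78 °C
Reagents that add atoms: lithium dimethylcuprate [Li+].C[Cu-]C
Why: Conjugate addition of the Gilman cuprate to the ynoate is a syn carbocupration, and protonation of the alkenylcuprate with retention at −78 °C should give the Z enoate (C10 cis to the ester) without a base that could touch the C10 hydrogen.

Step 10
Reactants: 17 methyl (2Z)-3-[(1S,2E)-2-(but-3-en-1-ylidene)-3,3-dimethylcyclohexyl]but-2-enoate
Product: 20 methyl 2-[(1R,2S,8aS)-1,2,5,5-tetramethyl-1,2,3,5,6,7,8,8a-octahydronaphthalen-1-yl]acetate, via secondary C8 radical 18 (not isolated), via cyclised C11 ester radical 19 (not isolated)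
Conditions: Fe(acac)3 (0.5 equiv), PhSiH3 (2.5 equiv, slow addition), EtOH/ethylene glycol 5:1, 0.01 M, 60 °C
Reagents that add atoms: none
Why: Fe(acac)3 and PhSiH3 in ethanol should form an iron hydride that gives a hydrogen atom to the terminal CH2 of the vinyl group; the secondary C8 radical 18 adds to C9 of the enoate and closes ring B in a 6-exo-trig mode, and the C11 α-ester radical 19 is reduced by divalent iron and protonated by ethanol to the CH2CO2Me group. The closest known reaction type is the iron-hydride HAT-initiated reductive (Giese-type) conjugate cyclisation of unactivated alkenes onto β,β-disubstituted acrylates, which forms quaternary centres. C9 is set by C10: A1,3 strain with the cis ester on C11 holds H10 in the enoate plane, the tethered radical can reach only the face on which C5 lies, and the C9 methyl ends axial and trans to H10 (the E enoate would close to the same product but with a weaker rotamer bias). C8 is set in the chair-like transition state, in which the radical carbon turns its methyl pseudoequatorial, anti to C6 and into the sector between the C9 methyl and C11 rather than beside C10, which places it cis to the C9 methyl. The step needs hydrogen-atom transfer at the vinyl group only, and that is the one unhindered, electron-neutral alkene: C5=C6 is shielded by the C4 methyl groups and C10, and the enoate is electron-poor. The exocyclic alkene with C7 cis to C10 already fixes four of the six ring atoms; dilution and slow silane addition should keep reduction of radical 18 behind ring closure, and 3-exo attack on C5=C6 is reversible and leads nowhere.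

Step 11
Reactants: 20 methyl 2-[(1R,2S,8aS)-1,2,5,5-tetramethyl-1,2,3,5,6,7,8,8a-octahydronaphthalen-1-yl]acetate
Product: 21 2-[(1R,2S,8aS)-1,2,5,5-tetramethyl-1,2,3,5,6,7,8,8a-octahydronaphthalen-1-yl]acetic acid
Conditions: LiOH, THF/MeOH/H2O, 50 °C; 1 M HCl
Reagents that add atoms: lithium hydroxide [Li+].[OH-]
Why: Saponification by acyl substitution; none of C8, C9 and C10 is enolisable, and the alkene is inert to base.

Step 12
Reactants: 21 2-[(1R,2S,8aS)-1,2,5,5-tetramethyl-1,2,3,5,6,7,8,8a-octahydronaphthalen-1-yl]acetic acid; 22 2,5-dimethoxy-1,4-benzoquinone (3 equiv)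
Product: 24 2,5-dimethoxy-3-{[(1R,2S,8aS)-1,2,5,5-tetramethyl-1,2,3,5,6,7,8,8a-octahydronaphthalen-1-yl]methyl}cyclohexa-2,5-diene-1,4-dione, via primary C11 radical 23 (not isolated)
Conditions: AgNO3 (0.3 equiv), (NH4)2S2O8 (1.5 equiv), MeCN/H2O 1:1, 65 °C
Reagents that add atoms: none
Why: Silver-catalysed persulfate decarboxylation (Minisci-type radical alkylation of a quinone): divalent silver oxidises the carboxylate, loss of CO2 gives the primary C11 radical, which adds to an unsubstituted quinone carbon, and the adduct is re-oxidised to the alkylquinone; C11 could reach C5=C6 only by 4-exo or 5-endo closure, so it should not cyclise.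

Step 13
Reactants: 24 2,5-dimethoxy-3-{[(1R,2S,8aS)-1,2,5,5-tetramethyl-1,2,3,5,6,7,8,8a-octahydronaphthalen-1-yl]methyl}cyclohexa-2,5-diene-1,4-dione
Product: 25 2-hydroxy-5-methoxy-3-{[(1R,2S,8aS)-1,2,5,5-tetramethyl-1,2,3,5,6,7,8,8a-octahydronaphthalen-1-yl]methyl}cyclohexa-2,5-diene-1,4-dione
Conditions: 2 M KOH, MeOH, 23 → 50 °C; 1 M HCl
Reagents that add atoms: potassium hydroxide [K+].[OH-]
Why: Addition–elimination of hydroxide at a vinylogous ester carbon; the methoxy group beside the bulky chain is twisted out of conjugation and is the one that 3-alkyl-2,5-dimethoxybenzoquinones exchange first, and the hydroxyquinone anion formed resists a second exchange.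

Step 14
Reactants: 25 2-hydroxy-5-methoxy-3-{[(1R,2S,8aS)-1,2,5,5-tetramethyl-1,2,3,5,6,7,8,8a-octahydronaphthalen-1-yl]methyl}cyclohexa-2,5-diene-1,4-dione; 26 isopentylamine (3 equiv)
Product: 27 nakijiquinone M, 2-hydroxy-5-[(3-methylbutyl)amino]-3-{[(1R,2S,8aS)-1,2,5,5-tetramethyl-1,2,3,5,6,7,8,8a-octahydronaphthalen-1-yl]methyl}cyclohexa-2,5-diene-1,4-dione
Conditions: EtOH, 23 °C; dilute HCl wash
Reagents that add atoms: none
Why: Addition–elimination of the primary amine at the remaining vinylogous ester carbon gives the vinylogous amide; the ionised 2-hydroxy group is no leaving group, so only the methoxy group is replaced.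

**Compound list**

1 | 2,2-dimethylcyclohexanone | CC1(C)CCCCC1=O | starting material
2 | 2,4,6-tri(propan-2-yl)benzenesulfonohydrazide | CC(C)c1cc(C(C)C)c(S(=O)(=O)NN)c(C(C)C)c1 | starting material
3 | (E)-N′-(2,2-dimethylcyclohexylidene)-2,4,6-tri(propan-2-yl)benzenesulfonohydrazide | CC(C)c1cc(C(C)C)c(S(=O)(=O)N/N=C2\CCCCC2(C)C)c(C(C)C)c1 | intermediate
4 | (6,6-dimethylcyclohex-1-en-1-yl)lithium | [Li]C1=CCCCC1(C)C | intermediate
5 | 6,6-dimethylcyclohex-1-ene-1-carbaldehyde | CC1(C)CCCC=C1C=O | intermediate
6 | allylboronic acid pinacol ester | C=CCB1OC(C)(C)C(C)(C)O1 | starting material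
7 | 2-{[(1R)-1-(6,6-dimethylcyclohex-1-en-1-yl)but-3-en-1-yl]oxy}-4,4,5,5-tetramethyl-1,3,2-dioxaborolane | C=CC[C@@H](OB1OC(C)(C)C(C)(C)O1)C1=CCCCC1(C)C | intermediate
8 | (1R)-1-(6,6-dimethylcyclohex-1-en-1-yl)but-3-en-1-ol | C=CC[C@@H](O)C1=CCCCC1(C)C | intermediate
9 | tributyl({[(1R)-1-(6,6-dimethylcyclohex-1-en-1-yl)but-3-en-1-yl]oxy}methyl)stannane | C=CC[C@@H](OC[Sn](CCCC)(CCCC)CCCC)C1=CCCCC1(C)C | intermediate
10 | ({[(1R)-1-(6,6-dimethylcyclohex-1-en-1-yl)but-3-en-1-yl]oxy}methyl)lithium | C=CC[C@@H](OC[Li])C1=CCCCC1(C)C | intermediate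
11 | [(1R,2E)-2-(but-3-en-1-ylidene)-3,3-dimethylcyclohexyl]methanol (butenyl chain cis to C10) | C=CC/C=C1/C(C)(C)CCC[C@H]1CO | intermediate
12 | (1R,2E)-2-(but-3-en-1-ylidene)-3,3-dimethylcyclohexane-1-carbaldehyde | C=CC/C=C1/C(C)(C)CCC[C@H]1C=O | intermediate
13 | (1S,2E)-2-(but-3-en-1-ylidene)-1-(2,2-dibromoethenyl)-3,3-dimethylcyclohexane | C=CC/C=C1/C(C)(C)CCC[C@H]1C=C(Br)Br | intermediate
14 | {[(1S,2E)-2-(but-3-en-1-ylidene)-3,3-dimethylcyclohexyl]ethynyl}lithium | C=CC/C=C1/C(C)(C)CCC[C@H]1C#C[Li] | intermediate
15 | methyl 3-[(1S,2E)-2-(but-3-en-1-ylidene)-3,3-dimethylcyclohexyl]prop-2-ynoate | C=CC/C=C1/C(C)(C)CCC[C@H]1C#CC(=O)OC | intermediate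
16 | lithium methyl(alkenyl)cuprate of 15 (copper on C11, cis to the new C9 methyl) | C=CC/C=C1/C(C)(C)CCC[C@H]1/C(C)=C(/[Cu-]C)C(=O)OC.[Li+] | intermediate
17 | methyl (2Z)-3-[(1S,2E)-2-(but-3-en-1-ylidene)-3,3-dimethylcyclohexyl]but-2-enoate | C=CC/C=C1/C(C)(C)CCC[C@H]1/C(C)=C\C(=O)OC | intermediate
18 | secondary C8 radical of 17 (hydrogen added to the terminal CH2) | C[CH]C/C=C1/C(C)(C)CCC[C@H]1/C(C)=C\C(=O)OC | intermediate
19 | cyclised C11 α-ester radical (ring B closed, C8 and C9 set) | COC(=O)[CH][C@@]1(C)[C@@H]2CCCC(C)(C)C2=CC[C@@H]1C | intermediate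
20 | methyl 2-[(1R,2S,8aS)-1,2,5,5-tetramethyl-1,2,3,5,6,7,8,8a-octahydronaphthalen-1-yl]acetate | COC(=O)C[C@@]1(C)[C@@H]2CCCC(C)(C)C2=CC[C@@H]1C | intermediate
21 | 2-[(1R,2S,8aS)-1,2,5,5-tetramethyl-1,2,3,5,6,7,8,8a-octahydronaphthalen-1-yl]acetic acid | OC(=O)C[C@@]1(C)[C@@H]2CCCC(C)(C)C2=CC[C@@H]1C | intermediate
22 | 2,5-dimethoxy-1,4-benzoquinone | COC1=CC(=O)C(OC)=CC1=O | starting material
23 | primary C11 radical of 21 after loss of CO2 | [CH2][C@@]1(C)[C@@H]2CCCC(C)(C)C2=CC[C@@H]1C | intermediate
24 | 2,5-dimethoxy-3-{[(1R,2S,8aS)-1,2,5,5-tetramethyl-1,2,3,5,6,7,8,8a-octahydronaphthalen-1-yl]methyl}cyclohexa-2,5-diene-1,4-dione | COC1=CC(=O)C(OC)=C(C[C@@]2(C)[C@@H]3CCCC(C)(C)C3=CC[C@@H]2C)C1=O | intermediate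
25 | 2-hydroxy-5-methoxy-3-{[(1R,2S,8aS)-1,2,5,5-tetramethyl-1,2,3,5,6,7,8,8a-octahydronaphthalen-1-yl]methyl}cyclohexa-2,5-diene-1,4-dione | COC1=CC(=O)C(O)=C(C[C@@]2(C)[C@@H]3CCCC(C)(C)C3=CC[C@@H]2C)C1=O | intermediate
26 | isopentylamine (3-methylbutan-1-amine) | CC(C)CCN | starting material
27 | nakijiquinone M | CC(C)CCNC1=CC(=O)C(O)=C(C[C@@]2(C)[C@@H]3CCCC(C)(C)C3=CC[C@@H]2C)C1=O | target

**Step count**

Total steps: 14. Longest linear sequence: 14 steps, from 2,2-dimethylcyclohexanone 1 to 27.

**Steps most likely to fail**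

Risk 1, step 10. Three things may go wrong.
- Hydrogen-atom transfer may not stay at the vinyl group: the C5=C6 alkene could take up a hydrogen atom and the double bond could migrate toward C10.
- The C8 radical may be reduced before it closes, because closure needs the ring A conformer in which the enoate is equatorial and presses against C7.
- The two faces of the flat C8 radical may be told apart less well at 60 °C.

The fallback sets out from 17 and comes back at 20. Oxymercuration–demercuration of the vinyl group (Hg(OAc)2, THF/H2O; NaBH4, NaOH) should give the secondary alcohol methyl (2Z)-3-[(1S,2E)-2-(3-hydroxybutylidene)-3,3-dimethylcyclohexyl]but-2-enoate F1 as a mixture at C8, which does not matter. Appel iodination (I2, PPh3, imidazole, CH2Cl2, 0 °C) should give methyl (2Z)-3-[(1S,2E)-2-(3-iodobutylidene)-3,3-dimethylcyclohexyl]but-2-enoate F2. A tin hydride Giese cyclisation (Bu3SnH by syringe pump, Et3B/air, toluene, −78 → 0 °C) then makes the same C8 radical by iodine abstraction. No metal hydride comes near the other alkenes, and the lower temperature should enlarge the pseudoequatorial preference. The product is 20.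

Risk 2, step 12. The sulfate radical anion or divalent silver may oxidise the C5=C6 alkene, the nucleophilic primary radical may add slowly to the electron-rich quinone, and the product may be alkylated a second time. The fallback sets out from 21 and comes back at 24. Esterification with N-hydroxyphthalimide (N,N′-diisopropylcarbodiimide, DMAP, CH2Cl2) gives the redox-active ester 1,3-dioxoisoindolin-2-yl 2-[(1R,2S,8aS)-1,2,5,5-tetramethyl-1,2,3,5,6,7,8,8a-octahydronaphthalen-1-yl]acetate F3. Nickel-catalysed decarboxylative arylation (NiCl2(dme), 4,4′-di-tert-butyl-2,2′-bipyridine, THF/DMF, 23 °C) couples it with chloro(2,3,5,6-tetramethoxyphenyl)zinc F4, made from 1,2,4,5-tetramethoxybenzene with n-BuLi and then ZnCl2. This should give 3-{[(1R,2S,8aS)-1,2,5,5-tetramethyl-1,2,3,5,6,7,8,8a-octahydronaphthalen-1-yl]methyl}-1,2,4,5-tetramethoxybenzene F5. Oxidative demethylation with (NH4)2Ce(NO3)6 in MeCN/H2O at 0 °C turns either para pair of methoxy groups into the same quinone 24.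

Risk 3, step 3. Face selection in the allyl transfer to this hindered, α-branched enal may be poor, and the enantiomeric purity of every later compound depends on it. The fallback sets out from 5 and comes back at 8. Allylmagnesium bromide (THF, −78 °C) gives racemic 1-(6,6-dimethylcyclohex-1-en-1-yl)but-3-en-1-ol F6. Dess–Martin oxidation gives 1-(6,6-dimethylcyclohex-1-en-1-yl)but-3-en-1-one F7, kept cold and free of base so that the vinyl group does not move into conjugation. Corey–Bakshi–Shibata reduction follows, with (S)-1-methyl-3,3-diphenyltetrahydro-1H,3H-pyrrolo[1,2-c][1,3,2]oxazaborole and catecholborane in toluene at −78 °C. The cyclohexenyl group acts as the large substituent, and the reduction should give (R)-alcohol 8; catecholborane leaves the terminal alkene alone at this temperature.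

**Further compounds**

F1 | step 10 | methyl (2Z)-3-[(1S,2E)-2-(3-hydroxybutylidene)-3,3-dimethylcyclohexyl]but-2-enoate (both C8 epimers) | CC(O)C/C=C1/C(C)(C)CCC[C@H]1/C(C)=C\C(=O)OC
F2 | step 10 | methyl (2Z)-3-[(1S,2E)-2-(3-iodobutylidene)-3,3-dimethylcyclohexyl]but-2-enoate (both C8 epimers) | CC(I)C/C=C1/C(C)(C)CCC[C@H]1/C(C)=C\C(=O)OC
F3 | step 12 | 1,3-dioxoisoindolin-2-yl 2-[(1R,2S,8aS)-1,2,5,5-tetramethyl-1,2,3,5,6,7,8,8a-octahydronaphthalen-1-yl]acetate | O=C(C[C@@]1(C)[C@@H]2CCCC(C)(C)C2=CC[C@@H]1C)ON1C(=O)c2ccccc2C1=O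
F4 | step 12 | chloro(2,3,5,6-tetramethoxyphenyl)zinc | COc1cc(OC)c(OC)c([Zn]Cl)c1OC
F5 | step 12 | 3-{[(1R,2S,8aS)-1,2,5,5-tetramethyl-1,2,3,5,6,7,8,8a-octahydronaphthalen-1-yl]methyl}-1,2,4,5-tetramethoxybenzene | COc1cc(OC)c(OC)c(C[C@@]2(C)[C@@H]3CCCC(C)(C)C3=CC[C@@H]2C)c1OC
F6 | step 3 | racemic 1-(6,6-dimethylcyclohex-1-en-1-yl)but-3-en-1-ol | C=CCC(O)C1=CCCCC1(C)C
F7 | step 3 | 1-(6,6-dimethylcyclohex-1-en-1-yl)but-3-en-1-one | C=CCC(=O)C1=CCCCC1(C)C
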